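## Retrosynthetic overview
1. Target ⇒ its primary O‑TBS ether, which is cleaved with fluoride in the same flask as the key step.
2. C2–C3 cut (key step): 11‑(furyl)undecanal acts as an acyl anion equivalent and adds to the N‑acetyl imine of TBSO‑acetaldehyde under chiral triazolylidene catalysis. This forms the bond and sets C2 (S), the only stereocentre.
3. The imine comes from an α‑amido sulfone, made from TBSO‑acetaldehyde, acetamide and p‑toluenesulfinic acid.
4. The aldehyde comes from linear hydroformylation of a decenylfuran. The decenylfuran comes from two successive α‑lithiation/alkylations of 3,4‑dimethylfuran (propyl iodide, then 10‑bromodec‑1‑ene).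
5. Rings: the furan (ring A) is bought intact, so no ring is formed.

Assumption: the chain is read as ten CH2 groups between furan C5 and the ketone carbon, and 3,4‑dimethylfuran, 10‑bromodec‑1‑ene, (tert‑butyldimethylsilyloxy)acetaldehyde and p‑toluenesulfinic acid are taken as catalogue chemicals.

Handling: all tetraalkylfurans are kept under argon and away from light and strong acid.

Catalyst of step 5 (from cis‑1‑amino‑2‑indanol; its configuration is not encoded in the SMILES): Clc1cc(Cl)cc(Cl)c1-[n+]2cn3c(n2)COC4Cc5ccccc5C34.F[B-](F)(F)F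

## Route

Step 1
Reactants: 1 3,4‑dimethylfuran; 2 1‑iodopropane
Product: 4 3,4‑dimethyl‑2‑propylfuran, via furyllithium 3 (not isolated)
Conditions: n‑BuLi (1.05 equiv), THF, −78 to 0 °C, 1.5 h; then 2 (1.1 equiv), −78 °C to rt; distil
Reagents that add atoms: 1‑iodopropane (2), CCCI
Why: The furan α‑C–H is the most acidic site, so lithiation followed by SN2 alkylation with a primary iodide (heteroaryl lithiation–alkylation) gives the mono‑propyl furan; no stereocentre is formed.

Step 2
Reactants: 4 3,4‑dimethyl‑2‑propylfuran; 5 10‑bromodec‑1‑ene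
Product: 7 2‑(dec‑9‑en‑1‑yl)‑3,4‑dimethyl‑5‑propylfuran, via furyllithium 6 (not isolated)
Conditions: n‑BuLi (1.1 equiv), TMEDA (1.1 equiv), THF, 0 °C to rt, 2 h; then 5 (1.05 equiv), DMPU (2 equiv), −20 °C to rt, 12 h
Reagents that add atoms: 10‑bromodec‑1‑ene (5), C=CCCCCCCCCBr
Why: Only one ring C–H remains, so the same lithiation–SN2 alkylation is regiochemically unambiguous, and the remote terminal alkene is inert to the organolithium.

Step 3
Reactants: 7 2‑(dec‑9‑en‑1‑yl)‑3,4‑dimethyl‑5‑propylfuran
Product: 8 11‑(3,4‑dimethyl‑5‑propylfuran‑2‑yl)undecanal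
Conditions: Rh(acac)(CO)2 (0.5 mol %), 4,5‑bis(diphenylphosphino)‑9,9‑dimethylxanthene (2 mol %), CO/H2 (1:1, 10 bar), toluene, 80 °C, 16 h
Reagents that add atoms: carbon monoxide, [C-]#[O+]
Why: Hydroformylation of a 1‑alkene with a wide‑bite‑angle diphosphine is strongly linear‑selective, and it is neutral and non‑oxidising, so the electron‑rich furan survives while the missing carbon arrives already at the aldehyde level.

Step 4
Reactants: 9 (tert‑butyldimethylsilyloxy)acetaldehyde; 10 acetamide; 11 4‑methylbenzenesulfinic acid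
Product: 12 N‑{2‑[(tert‑butyldimethylsilyl)oxy]‑1‑[(4‑methylphenyl)sulfonyl]ethyl}acetamide (racemic)
Conditions: 9 (1.1 equiv), 10 (1.0 equiv), 11 (1.1 equiv), MgSO4, CH2Cl2, rt, 24 h; crystallise from CH2Cl2/hexane, −20 °C
Reagents that add atoms: acetamide (10), CC(N)=O; 4‑methylbenzenesulfinic acid (11), Cc1ccc(cc1)S(=O)O
Why: In this three‑component α‑amidoalkylation (Mannich‑type condensation) sulfinate traps the hemiaminal/N‑acyliminium pair and crystallisation pulls the equilibrium; the aprotic medium spares the TBS ether, and the uncontrolled sulfone stereocentre is erased in step 5.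

Step 5
Reactants: 8 11‑(3,4‑dimethyl‑5‑propylfuran‑2‑yl)undecanal; 12 N‑{2‑[(tert‑butyldimethylsilyl)oxy]‑1‑[(4‑methylphenyl)sulfonyl]ethyl}acetamide
Product: 15 N‑[(2S)‑13‑(3,4‑dimethyl‑5‑propylfuran‑2‑yl)‑1‑hydroxy‑3‑oxotridecan‑2‑yl]acetamide (target), via N‑acetyl imine 13 (not isolated), via silyl ether 14 (not isolated)
Conditions: 8 (1.0 equiv), 12 (1.3 equiv, three portions), cis‑2‑(2,4,6‑trichlorophenyl)‑5a,10b‑dihydro‑4H,6H‑indeno[2,1‑b][1,2,4]triazolo[4,3‑d][1,4]oxazin‑2‑ium tetrafluoroborate (15 mol %, whichever enantiomer gives the 2S product), 1,2,2,6,6‑pentamethylpiperidine (2.0 equiv), CH2Cl2 (0.2 M), 0 °C, 24 h; then Et3N·3HF (4 equiv), MeCN, 0 °C to rt, 8 h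
Reagents that add atoms: none
Why: Proposed new method: enantioselective carbene‑catalysed cross‑aza‑benzoin coupling of an unbranched aliphatic aldehyde with an enolisable, α‑oxygenated N‑acetyl aldimine; the hindered amine frees the triazolylidene, which adds to 8 to give the enaminol (Breslow‑type acyl anion equivalent), while the same base reversibly expels sulfinate from 12, so 13 is present only in traces and is captured before it tautomerises to the enamide or ties up the carbene; C–C bond formation is expected through a closed transition state in which the enaminol O–H binds the acylimine, the indane wall closes one enaminol face and the CH2OTBS arm turns away from the trichlorophenyl group, so with the appropriate catalyst enantiomer the Re face of the imine carbon is attacked and C2 becomes S; collapse of the adduct returns the carbene, and the acidic fluoride added to the same flask quenches base and carbene (no epimerisation, no E1cB loss of silanolate) while cleaving the primary TBS ether; the trichlorophenyl salt is chosen because sulfinate could attack a pentafluorophenyl ring; the closest known reaction types are the racemic thiazolium‑catalysed coupling of aldehydes with acylimines released from α‑amido sulfones and the triazolium‑catalysed enantioselective cross‑aza‑benzoin of aliphatic aldehydes with non‑enolisable N‑Boc aryl aldimines.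

## Compound list
1 | 3,4‑dimethylfuran | Cc1cocc1C | starting material
2 | 1‑iodopropane | CCCI | starting material
3 | (3,4‑dimethylfuran‑2‑yl)lithium | [Li]c1occ(C)c1C | intermediate
4 | 3,4‑dimethyl‑2‑propylfuran | CCCc1occ(C)c1C | intermediate
5 | 10‑bromodec‑1‑ene | C=CCCCCCCCCBr | starting material
6 | (3,4‑dimethyl‑5‑propylfuran‑2‑yl)lithium | [Li]c1oc(CCC)c(C)c1C | intermediate
7 | 2‑(dec‑9‑en‑1‑yl)‑3,4‑dimethyl‑5‑propylfuran | CCCc1oc(CCCCCCCCC=C)c(C)c1C | intermediate
8 | 11‑(3,4‑dimethyl‑5‑propylfuran‑2‑yl)undecanal | CCCc1oc(CCCCCCCCCCC=O)c(C)c1C | intermediate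
9 | (tert‑butyldimethylsilyloxy)acetaldehyde | CC(C)(C)[Si](C)(C)OCC=O | starting material
10 | acetamide | CC(N)=O | starting material
11 | 4‑methylbenzenesulfinic acid (p‑toluenesulfinic acid) | Cc1ccc(cc1)S(=O)O | starting material
12 | N‑{2‑[(tert‑butyldimethylsilyl)oxy]‑1‑[(4‑methylphenyl)sulfonyl]ethyl}acetamide, racemic | CC(=O)NC(CO[Si](C)(C)C(C)(C)C)S(=O)(=O)c1ccc(C)cc1 | intermediate
13 | N‑{(E)‑2‑[(tert‑butyldimethylsilyl)oxy]ethylidene}acetamide | CC(=O)/N=C/CO[Si](C)(C)C(C)(C)C | intermediate
14 | N‑[(2S)‑1‑[(tert‑butyldimethylsilyl)oxy]‑13‑(3,4‑dimethyl‑5‑propylfuran‑2‑yl)‑3‑oxotridecan‑2‑yl]acetamide | CCCc1oc(CCCCCCCCCCC(=O)[C@H](CO[Si](C)(C)C(C)(C)C)NC(C)=O)c(C)c1C | intermediate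
15 | N‑[(2S)‑13‑(3,4‑dimethyl‑5‑propylfuran‑2‑yl)‑1‑hydroxy‑3‑oxotridecan‑2‑yl]acetamide | CCCc1oc(CCCCCCCCCCC(=O)[C@H](CO)NC(C)=O)c(C)c1C | target

## Step count and risks
Total steps: 5. Longest linear sequence: 4 (steps 1, 2, 3, 5). Step 4 is a one‑step side branch.

**Step 5 (proposed new step).**
- Failure modes: 13 may tautomerise to the enamide, the imine may sequester the carbene, 8 may homocouple to the acyloin, 14 may lose silanolate by β‑elimination, and the ee may erode.
- Facial sense: it cannot be taken from precedent for this imine class. It is checked on the first run by chiral HPLC against material from the fallback below. Both antipodes of the salt, from the two cis‑aminoindanols, are equally available. A final recrystallisation of 15 can raise the ee.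
- Fallback: known chemistry, achiral inputs, a chiral ammonium salt as the only source of asymmetry. It sets out from 8 and comes back at 14. A phase‑transfer‑catalysed direct aldol joins tert‑butyl N‑(diphenylmethylene)glycinate to 8. The catalyst (2 mol %) is the (S,S) N‑spiro quaternary ammonium bromide built from two 2,2'‑bis(methylene)‑1,1'‑binaphthyl units, one of which carries 3,5‑bis[3,5‑bis(trifluoromethyl)phenyl]phenyl groups at C3 and C3'; this is the antipode that gives D‑amino acids in glycinate alkylations. In toluene/1% aq NaOH with NH4Cl (10 mol %) at 0 °C it gives the anti adduct tert‑butyl (2R,3R)‑13‑(3,4‑dimethyl‑5‑propylfuran‑2‑yl)‑2‑[(diphenylmethylidene)amino]‑3‑hydroxytridecanoate F1. Aqueous citric acid (0.5 M) in THF frees tert‑butyl (2R,3R)‑2‑amino‑13‑(3,4‑dimethyl‑5‑propylfuran‑2‑yl)‑3‑hydroxytridecanoate F2. LiAlH4 (THF, 0 °C) gives (2S,3R)‑2‑amino‑13‑(3,4‑dimethyl‑5‑propylfuran‑2‑yl)tridecane‑1,3‑diol F3. Ac2O (1.05 equiv) in MeOH gives N‑[(2S,3R)‑13‑(3,4‑dimethyl‑5‑propylfuran‑2‑yl)‑1,3‑dihydroxytridecan‑2‑yl]acetamide F4. TBSCl/imidazole (CH2Cl2, 0 °C) silylates only the primary alcohol to give N‑[(2S,3R)‑1‑[(tert‑butyldimethylsilyl)oxy]‑13‑(3,4‑dimethyl‑5‑propylfuran‑2‑yl)‑3‑hydroxytridecan‑2‑yl]acetamide F5. Dess–Martin periodinane/NaHCO3 (CH2Cl2, 0 °C) then erases the C3 carbinol centre and gives 14, which takes up the fluoride stage of step 5. The 2R descriptor of the ester becomes 2S after reduction only because the CIP priorities change; the spatial arrangement stays the same.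

**Step 4.**
- Failure modes: acetamide is a weak nucleophile, the sulfone may revert, and the sulfinic acid may nick the TBS ether.
- Fallback: a different imine reservoir with no sulfinic acid. It sets out from 9 and 10 and comes back at 13. Condensation of 9 and 10 with 1H‑benzotriazole (toluene, molecular sieves, rt to 60 °C; benzotriazole‑mediated amidoalkylation) gives N‑{1‑(1H‑benzotriazol‑1‑yl)‑2‑[(tert‑butyldimethylsilyl)oxy]ethyl}acetamide F6. F6 replaces 12 in step 5 and releases the same imine 13 with the amine base.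

**Step 2.**
- Failure modes: SN2 of the hindered, basic furyllithium may be sluggish, E2 on the bromide may compete, and lithiation may be incomplete.
- Fallback: cross‑coupling in place of SN2. It sets out from 6 and comes back at 7. Transmetalation of 6 with ZnCl2 (THF, 0 °C) gives chloro(3,4‑dimethyl‑5‑propylfuran‑2‑yl)zinc F7. Negishi coupling of F7 with 5 (2 mol % [1,3‑bis(2,6‑diisopropylphenyl)imidazol‑2‑ylidene](3‑chloropyridine)palladium dichloride, LiBr, THF/N‑methylpyrrolidone, rt) gives 7 under essentially non‑basic conditions.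

## Further compounds
F1 | step 5 | tert‑butyl (2R,3R)‑13‑(3,4‑dimethyl‑5‑propylfuran‑2‑yl)‑2‑[(diphenylmethylidene)amino]‑3‑hydroxytridecanoate | CCCc1oc(CCCCCCCCCC[C@@H](O)[C@H](C(=O)OC(C)(C)C)N=C(c2ccccc2)c2ccccc2)c(C)c1C
F2 | step 5 | tert‑butyl (2R,3R)‑2‑amino‑13‑(3,4‑dimethyl‑5‑propylfuran‑2‑yl)‑3‑hydroxytridecanoate | CCCc1oc(CCCCCCCCCC[C@@H](O)[C@H](C(=O)OC(C)(C)C)N)c(C)c1C
F3 | step 5 | (2S,3R)‑2‑amino‑13‑(3,4‑dimethyl‑5‑propylfuran‑2‑yl)tridecane‑1,3‑diol | CCCc1oc(CCCCCCCCCC[C@@H](O)[C@H](CO)N)c(C)c1C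
F4 | step 5 | N‑[(2S,3R)‑13‑(3,4‑dimethyl‑5‑propylfuran‑2‑yl)‑1,3‑dihydroxytridecan‑2‑yl]acetamide | CCCc1oc(CCCCCCCCCC[C@@H](O)[C@H](CO)NC(C)=O)c(C)c1C
F5 | step 5 | N‑[(2S,3R)‑1‑[(tert‑butyldimethylsilyl)oxy]‑13‑(3,4‑dimethyl‑5‑propylfuran‑2‑yl)‑3‑hydroxytridecan‑2‑yl]acetamide | CCCc1oc(CCCCCCCCCC[C@@H](O)[C@H](CO[Si](C)(C)C(C)(C)C)NC(C)=O)c(C)c1C
F6 | step 4 | N‑{1‑(1H‑benzotriazol‑1‑yl)‑2‑[(tert‑butyldimethylsilyl)oxy]ethyl}acetamide, racemic | CC(=O)NC(CO[Si](C)(C)C(C)(C)C)n1nnc2ccccc12
F7 | step 2 | chloro(3,4‑dimethyl‑5‑propylfuran‑2‑yl)zinc | CCCc1oc([Zn]Cl)c(C)c1C
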